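# The target by an Achmatowicz / oxidopyrylium [5+2] route

## Analysis of the target

The target (33) is a daucane-type sesquiterpenoid ester in which a cyclopentane (C1–C5) is trans-fused along C1–C5 to a cycloheptane (C1, C5–C10). The numbering used throughout is: C1 (quaternary, angular methyl), C2 and C3 (methylenes), C4 (tertiary carbinol carrying the isopropyl group), C5 (ring-fusion CH), C6 (angeloyloxy carbinol), C7 (methylene), C8–C9 (epoxide, methyl on C8), C10 (free secondary carbinol). There are seven stereocentres (1S,4R,5S,6S,8R,9S,10S). With the C1 methyl defined as β, the C4 hydroxyl is also β (isopropyl α), while H-5, the C6 ester oxygen, the epoxide oxygen and the C10 hydroxyl all lie on the α-face. The sensitive groups are the angelate (Z to E isomerisation to the tiglate under nucleophilic or basic conditions), the trisubstituted epoxide next to a free carbinol (acid) and the tertiary alcohol (elimination). The difficulty lies in three places: C5 sits between two fully substituted carbons (C1 and C4), four of the seven ring carbons of the larger ring are functionalised, and the two secondary oxygens at C6 and C10 must be told apart. The route rests on one feature: C5–C6–C7–C8–C9 carries oxygen at C6 at the carbonyl level, a methyl-bearing sp2 carbon at C8 and oxygen at C9, which is the carbon pattern of a 5-methyl-3-oxidopyrylium whose ring oxygen spans C5 and C9; C1 and C10 are the two carbons of a 1,1-disubstituted alkene tied to C5 through C4–C3–C2.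

## Retrosynthetic reasoning

**Epoxide last (33 from 32).** The two C–O bonds of the epoxide are cut first. In 32 the 10α-hydroxyl is allylic to the C8=C9 alkene, so a metal-catalysed, hydroxyl-directed epoxidation should deliver oxygen to the α-face. The electron-poor angelate alkene is not a substrate. Placing this step last means no deprotection or basic step is run on the epoxy alcohol.

**Ester (32 from 31, and 31 from 28 and 29).** The C6–O acyl bond is cut. In 28 the C4 and C10 oxygens are triethylsilyl ethers and only the 6α-hydroxyl is free, so the C6/C10 question is settled by protection, not by selectivity. The forward reaction must acylate a hindered secondary alcohol without isomerising the (Z)-alkene of 29; the mixed anhydride 30 is used for that.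

**C5–H, C6–O and the C8=C9 alkene (28 from 27 from 25).** The C9–H bond of 28 comes from reduction of the vinyl triflate in 27. The C5–H and C6–O bonds come from one syn hydroboration of the C5=C6 alkene of 25 on the face away from the angular methyl. The order matters: while the C5=C6 alkene is hydroborated, the C8=C9 alkene is still its tetrasubstituted, electron-poor enol triflate and should not react. Only afterwards is it converted into the simple trisubstituted alkene.

**C10 oxygen (25 from 24 from 23 from 22).** The C10–O bond is cut back to ketone 22 (enol ether oxidation of 23, anti to the C1 methyl), and the triflate of 25 to the same C9 carbonyl. Throughout this carbonyl chemistry the C5=C6 alkene stands in for the later C6 carbinol, so there is never a second ketone or a second free secondary hydroxyl to distinguish.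

**Bridge cleavage (22 from 21 from 19 from 18).** The C5–O bond of the cycloadduct lies α to the C6 carbonyl. It is cleaved through the hydrazone 20, which turns the C6 carbonyl and the C5–O bond into the C5=C6 alkene in one regiospecific operation and releases the C9 hydroxyl of 21. A plain electron-transfer cleavage to a C6 ketone was not chosen, because that ketone would enolise toward C7 when converted into an enol derivative and would later compete with the C9 ketone. The enone alkene of 18 is saturated first (19), since a hydrazone of the enone would cyclise by conjugate addition; C8 becomes sp2 again in 25.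

**Key disconnection (18 from 17 from 16).** The C1–C5 and C9–C10 bonds are cut together. This removes the cyclopentane, the seven-membered ring and the oxygen bridge at once and leads to the zwitterion 17 and its stable precursor 16. Cutting here places the C6 carbonyl, the C8 methyl and the C9 oxygen in the product without any later C–H oxidation in the larger ring, and it lets the one stereocentre that is easy to make in open-chain form (C4) control the rest.

**Pyranone (16 from 15 from 14, and 14 from 9 and 12).** The pyranone is the oxidative ring expansion product of furyl carbinol 14. The C5–furan bond is cut to aldehyde 9 and organolithium 13. Direct metallation of a 3-substituted furan gives both α-lithio isomers, so 13 is generated by halogen–metal exchange from bromide 12, whose substitution pattern is fixed by bromination and decarboxylation of acid 10.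

**C4 fragment (9 from 8 from 7, 7 from 5 and 6, 5 from 4, 4 from 1 and 2).** The C2–C3 bond is cut (epoxide opening of 5 by the allylic Grignard reagent 6), and the quaternary carbinol is traced to the asymmetric epoxidation of the 2-substituted allylic alcohol 4. A cyclic monoterpene alcohol that already contains this carbinol was considered as the source of C4. Its ring cleavage leaves one carbon too many between C4 and the aldehyde, and it gives a β-silyloxy aldehyde beside a methyl ketone, which invites elimination and intramolecular aldol reaction. The open-chain route was therefore preferred.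

## Alternatives that were turned down

**Alternative 1:** carbenoid cyclopropanation followed by a divinylcyclopropane Cope rearrangement.
- Disconnection: C1–C5 and C7–C8.
- Forward key step: the vinyl diazoketone A1 is decomposed with Rh2(PTAD)4 (divalent rhodium; ligand enantiomer chosen to give A2). The vinylcarbenoid cyclopropanates the trisubstituted alkene of the tether, and the cis-divinylcyclopropane formed first rearranges on warming to the hydroazulene dienone A2.
- For: it is catalytic and enantioselective, builds both rings and the C1 quaternary centre from an open-chain precursor in one operation, and needs no stoichiometric chiral reagent. On step count to the bicyclic skeleton it is stronger than the chosen route.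
- Against:
  - A2 carries one oxygen only (the C4 ketone). The C6, C9 and C10 oxygens and the epoxide would all have to be introduced afterwards.
  - Its C9=C10 alkene is one position away from where the target needs unsaturation, and C8 is sp3.
  - The C5=C6 alkene is conjugated to the C4 ketone, so the isopropyl nucleophile faces conjugate addition and enolisation.
  - Enantiocontrol in intramolecular cyclopropanation by a vinyl diazoketone is less secure than with donor/acceptor carbenoids, and such diazo compounds can close to pyrazoles.
- Comparison: the chosen route delivers three of the four functionalised positions of the larger ring (C6, C8, C9) with the ring-forming step and pays with a longer preparation of 16 and with the bridge cleavage.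

**Alternative 2:** asymmetric conjugate vinylation and aldol trapping.
- Disconnection: C1–C10 and C5–C6, no ring closure in the key step.
- Forward key step: Cu(OTf)2 with a chiral N-heterocyclic carbene ligand adds the vinyl Grignard reagent A4 to the enone A3, and the magnesium enolate is trapped with the iodoenal A5 to give the aldol A6.
- For: it is a convergent three-component coupling. A later closure between the vinyl iodide carbon and a C10 aldehyde would give the C10 carbinol and the C8=C9 alkene directly, which is the allylic alcohol the final epoxidation needs. On this point it is more direct than the enol ether oxidation and triflate reduction used here.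
- Against:
  - Forming a quaternary centre by copper-catalysed addition of an alkenyl Grignard reagent to a five-membered β-substituted enone is the least developed variant of that reaction.
  - The hindered enolate must add to A5, a β,γ-unsaturated aldehyde that slips easily into conjugation.
  - In A6 the C4 ketone still has to accept an isopropyl nucleophile next to a β-hydroxy group (retro-aldol) with the right facial sense.
  - The seven-membered ring closure and its C10 selectivity remain open.
- Comparison: the chosen route has more steps after ring formation but no unsolved ring closure, and its C4 centre is set before any ring exists.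

**Alternative 3:** samarium Barbier closure of the seven-membered ring, epoxide by displacement.
- Disconnection: C7–C8.
- Forward key step: SmI2 with catalytic NiI2 converts the primary iodide of A7 into an organosamarium that adds to the C8 methyl ketone and gives the tertiary carbinol A8.
- For: all carbons and all oxygens are present before the ring is closed, so nothing is oxidised afterwards, and the free tertiary hydroxyl is tolerated. In that respect it is stronger than the chosen route, which adjusts oxidation levels after the cycloaddition.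
- Against:
  - A7 needs six stereocentres (C1, C4, C5, C6, C9, C10) assembled on a cyclopentane with three kinds of protecting group, which is a long linear sequence.
  - Its C7 iodide has a silyloxy group on the neighbouring C6, so reductive β-elimination to a terminal alkene competes with addition.
  - Seven-membered Barbier closures are slower than five- or six-membered ones.
  - The C8 configuration of A8 is not controlled, although the later epoxide closure by displacement at C9 demands one specific C8/C9 pair.
- Comparison: the chosen route sets C8 and C9 by a directed epoxidation of a planar alkene and needs only one stereocentre before ring formation.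

Key step: step 11

## Route

Assumption: compounds 14–16 are carried as mixtures of epimers at C5 (and, for 15 and 16, at C9); both centres become sp2 in 17, so their SMILES leave these two centres undefined.

Step 1
Reactants: 1 prop-2-yn-1-ol; 2 isopropylmagnesium chloride
Product: 4 3-methyl-2-methylidenebutan-1-ol, via chelated alkenylmagnesium alkoxide 3 (not isolated)
Conditions: i-PrMgCl (3 equiv), CuI (10 mol %), THF, 0 °C to rt; aq NH4Cl
Reagents that add atoms: none
Why: Copper-catalysed anti-carbomagnesiation of the propargylic alkoxide puts the alkyl group on the internal alkyne carbon and magnesium on the terminal one (five-membered chelate); protonolysis gives the 2-substituted allylic alcohol. No stereocentre is formed.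

Step 2
Reactants: 4 3-methyl-2-methylidenebutan-1-ol
Product: 5 [(2R)-2-(propan-2-yl)oxiran-2-yl]methanol
Conditions: Ti(OiPr)4 (10 mol %), D-(−)-diisopropyl tartrate (12 mol %), t-BuOOH, 4 Å MS, CH2Cl2, −20 °C
Reagents that add atoms: tert-butyl hydroperoxide, CC(C)(C)OO
Why: Sharpless asymmetric epoxidation of a 2-substituted allylic alcohol; the titanium tartrate complex delivers oxygen to one enantioface, and the D-(−)-tartrate should give the (R)-epoxide. This sets C4 of the target.

Step 3
Reactants: 5 [(2R)-2-(propan-2-yl)oxiran-2-yl]methanol; 6 2-methylallylmagnesium chloride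
Product: 7 (2R)-5-methyl-2-(propan-2-yl)hex-5-ene-1,2-diol
Conditions: 6 (3 equiv), CuI (10 mol %), THF, −30 to 0 °C; aq NH4Cl
Reagents that add atoms: none
Why: Copper-catalysed SN2 opening of the 2,2-disubstituted epoxide at its CH2 terminus forms the C2–C3 bond. No bond to the quaternary carbon is broken, so its configuration is kept.

Step 4
Reactants: 7 (2R)-5-methyl-2-(propan-2-yl)hex-5-ene-1,2-diol
Product: 8 (2R)-5-methyl-2-(propan-2-yl)-1,2-bis(triethylsilyloxy)hex-5-ene
Conditions: TESOTf (2.5 equiv), 2,6-lutidine, CH2Cl2, −78 to 0 °C
Reagents that add atoms: triethylsilyl trifluoromethanesulfonate, CC[Si](CC)(CC)OS(=O)(=O)C(F)(F)F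
Why: The silyl triflate silylates the hindered tertiary hydroxyl as well as the primary one. The tertiary TES ether is the C4 protecting group for the rest of the route.

Step 5
Reactants: 8 (2R)-5-methyl-2-(propan-2-yl)-1,2-bis(triethylsilyloxy)hex-5-ene
Product: 9 (2R)-5-methyl-2-(propan-2-yl)-2-(triethylsilyloxy)hex-5-enal
Conditions: (COCl)2, DMSO, CH2Cl2, −78 to −30 °C; Et3N, −78 °C to rt
Reagents that add atoms: none
Why: Under Swern conditions a primary TES ether is cleaved and oxidised in the same flask, while the tertiary TES ether is inert. The aldehyde has no α-hydrogen and cannot epimerise or eliminate.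

Step 6
Reactants: 10 3-methylfuran-2-carboxylic acid
Product: 11 5-bromo-3-methylfuran-2-carboxylic acid
Conditions: Br2, AcOH, rt
Reagents that add atoms: bromine, BrBr
Why: Electrophilic bromination of a 2-furoic acid goes to the free α-position; the carboxyl group blocks the α-position next to the methyl group.

Step 7
Reactants: 11 5-bromo-3-methylfuran-2-carboxylic acid
Product: 12 2-bromo-4-methylfuran
Conditions: Cu powder, quinoline, 200 °C, product distilled out
Reagents that add atoms: none
Why: Copper-promoted protodecarboxylation of a furoic acid removes the blocking group and leaves the halogen on the α-carbon remote from the methyl group.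

Step 8
Reactants: 12 2-bromo-4-methylfuran; 9 (2R)-5-methyl-2-(propan-2-yl)-2-(triethylsilyloxy)hex-5-enal
Product: 14 (1RS,2R)-5-methyl-1-(4-methylfuran-2-yl)-2-(propan-2-yl)-2-(triethylsilyloxy)hex-5-en-1-ol, via (4-methylfuran-2-yl)lithium 13 (not isolated)
Conditions: 12, t-BuLi (2 equiv), Et2O, −78 °C; then 9, THF, −78 °C; AcOH/THF quench at −78 °C
Reagents that add atoms: none
Why: Bromine–lithium exchange gives the regiodefined 2-lithiofuran, which adds to the non-enolisable aldehyde. The new carbinol centre (C5) is lost later, so its ratio is irrelevant; the cold quench prevents migration of the silyl group from the tertiary to the new secondary oxygen.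

Step 9
Reactants: 14 (1RS,2R)-5-methyl-1-(4-methylfuran-2-yl)-2-(propan-2-yl)-2-(triethylsilyloxy)hex-5-en-1-ol
Product: 15 6-hydroxy-5-methyl-2-[(3R)-2,6-dimethyl-3-(triethylsilyloxy)hept-6-en-3-yl]-2H-pyran-3(6H)-one
Conditions: NBS (1.05 equiv), NaHCO3, NaOAc, THF/H2O 4:1, 0 °C
Reagents that add atoms: water, O
Why: Achmatowicz rearrangement: bromonium attack on the electron-rich furan, hydrolysis to the ene-dione and closure of the carbinol oxygen onto the aldehyde carbon give the pyranone hemiacetal. The furan reacts much faster than the 1,1-disubstituted alkene, and the 4-methyl group of the furan becomes the C5 methyl of the pyranone (C8 of the target).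

Step 10
Reactants: 15 6-hydroxy-5-methyl-2-[(3R)-2,6-dimethyl-3-(triethylsilyloxy)hept-6-en-3-yl]-2H-pyran-3(6H)-one
Product: 16 5-methyl-2-[(3R)-2,6-dimethyl-3-(triethylsilyloxy)hept-6-en-3-yl]-3-oxo-3,6-dihydro-2H-pyran-6-yl acetate
Conditions: Ac2O, pyridine, DMAP (cat.), CH2Cl2, 0 °C
Reagents that add atoms: acetic anhydride, CC(=O)OC(C)=O
Why: Acetylation of the anomeric hydroxyl gives the leaving group for pyrylium formation; all diastereomers are carried on together.

Step 11
Reactants: 16 5-methyl-2-[(3R)-2,6-dimethyl-3-(triethylsilyloxy)hept-6-en-3-yl]-3-oxo-3,6-dihydro-2H-pyran-6-yl acetate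
Product: 18 tricyclic enone (C6 ketone, C7=C8 with 8-methyl, oxygen bridge C5–O–C9 on the α-face, 1β-methyl, 4β-triethylsilyloxy, 4α-isopropyl), via 3-oxidopyrylium ylide 17 (not isolated)
Conditions: Et3N (3 equiv), MeCN (0.01 M), 60–80 °C
Reagents that add atoms: none
Why: Et3N removes the proton at pyranone C2 and acetate leaves from C6, so every diastereomer of 16 gives the same planar 3-oxidopyrylium 17; this adds across the tethered 1,1-disubstituted alkene in a concerted, thermally allowed [5+2] cycloaddition, the closest known reaction type being the intramolecular oxidopyrylium–alkene cycloaddition of Achmatowicz-derived acetoxypyranones with three-atom tethers. The C5–C1 bond closes the cyclopentane in the fused mode with the tether exo, that is on the side of the ring oxygen, which is the only orientation the three-atom chain C4–C3–C2 can reach; the C9–C10 bond completes the seven-membered carbocycle, which is spanned by the former ring oxygen. C5 and C9 follow from the pyrylium face that is attacked, and C1 from the exo tether: its methyl group is endo and anti to the oxygen bridge, so the cyclopentane is trans-fused to the seven-membered ring and the bridge oxygen sits where H-5 will later be. The selectivity the step needs is the pyrylium face relative to C4: with C3 rising toward the alkene, one of the two remaining C4 substituents must lie beside the oxido oxygen on C6, and allylic strain should put the slim C–O bond of the silyl ether there and the branched isopropyl group on the open ring-oxygen side, which is the arrangement that leads to the 1β-methyl/4β-silyloxy isomer 18. High dilution holds back dimerisation of 17, and the fully substituted C4 favours ring closure.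

Step 12
Reactants: 18 tricyclic enone
Product: 19 saturated bridged ketone (7,8-dihydro-18, 8β-methyl)
Conditions: H2 (1 atm), Pd/C, EtOAc, rt
Reagents that add atoms: none
Why: Catalytic hydrogenation of the enone alkene from the face of the oxygen bridge (the other face is screened by the C1–C10 bridge and its endo methyl group) should give the 8β-methyl ketone. This centre is temporary; EtOAc is used because alcoholic solvents promote loss of TES ethers over Pd/C.

Step 13
Reactants: 19 saturated bridged ketone
Product: 21 bicyclic alkenol (C5=C6, 9α-hydroxy, 8β-methyl, 1β-methyl, 4β-triethylsilyloxy), via C6 hydrazone 20 (not isolated)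
Conditions: N2H4·H2O, AcOH (cat.), EtOH, 80 °C; concentrate; KOtBu, DMSO, rt
Reagents that add atoms: none
Why: Kishner–Leonard (Wharton-type) eliminative reduction of an α-alkoxy ketone: the hydrazone anion expels the C5 alkoxide, whose C–O bond is aligned with the C=N π-system, and the alkenyl diazene loses N2 to leave the C5=C6 alkene and the C9 alkoxide. The alkene position is fixed by the mechanism, and the erased C5 centre is reset in step 18.

Step 14
Reactants: 21 bicyclic alkenol
Product: 22 Δ5-9-ketone
Conditions: Dess–Martin periodinane, NaHCO3, CH2Cl2, rt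
Reagents that add atoms: none
Why: Dess–Martin oxidation of the only free hydroxyl under neutral conditions; the ketone is not conjugated to the alkene, so no isomerisation is expected.

Step 15
Reactants: 22 Δ5-9-ketone
Product: 23 9-(triethylsilyloxy)-Δ5,Δ9-diene (TES enol ether toward C10)
Conditions: LDA, THF, −78 °C; TESCl, DMPU, −78 to 0 °C
Reagents that add atoms: chlorotriethylsilane, CC[Si](CC)(CC)Cl
Why: Kinetic deprotonation of an unsymmetrical ketone takes the methylene (C10) in preference to the methyl-bearing methine (C8); O-silylation fixes the C9=C10 enol ether.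

Step 16
Reactants: 23 9-(triethylsilyloxy)-Δ5,Δ9-diene
Product: 24 10α-(triethylsilyloxy)-Δ5-9-ketone
Conditions: mCPBA (1.05 equiv), NaHCO3, CH2Cl2, −20 to 0 °C
Reagents that add atoms: 3-chloroperbenzoic acid, OOC(=O)c1cccc(Cl)c1
Why: Rubottom oxidation: the electron-rich enol ether is epoxidised far faster than the hindered C5=C6 alkene, and the silyloxy epoxide rearranges with 1,4-silyl shift to the α-silyloxy ketone. Attack at C10 should come anti to the axial C1 methyl group, which gives the 10α-oxygen.

Step 17
Reactants: 24 10α-(triethylsilyloxy)-Δ5-9-ketone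
Product: 25 Δ5,Δ8-dienyl 9-triflate (C8=C9 enol triflate, 10α-triethylsilyloxy)
Conditions: KHMDS, THF, −78 °C; PhNTf2, −78 to 0 °C
Reagents that add atoms: N-phenylbis(trifluoromethanesulfonimide), O=S(=O)(N(c1ccccc1)S(=O)(=O)C(F)(F)F)C(F)(F)F
Why: The base removes H-8 in preference to H-10, which is flanked by the silyloxy group and the quaternary C1; O-triflation of the enolate gives the tetrasubstituted enol triflate and removes the temporary C8 centre.

Step 18
Reactants: 25 Δ5,Δ8-dienyl 9-triflate
Product: 27 6α-hydroxy-5α-H Δ8-9-triflate, via C6 alkylborane 26 (not isolated)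
Conditions: BH3·THF, THF, 0 °C to rt; NaBO3·4H2O, THF/H2O, rt
Reagents that add atoms: sodium perborate, [Na+].[Na+].O[B-]1(O)OO[B-](O)(O)OO1
Why: Syn hydroboration of the trisubstituted C5=C6 alkene puts boron on C6 and hydrogen on C5 from the α-face, away from the C1 methyl and the C4 silyloxy group (the analogy is hydroboration next to an angular methyl group in fused ring systems); oxidation with retention gives 6α-OH and 5α-H, that is the trans ring fusion. The tetrasubstituted, electron-poor enol triflate should not be hydroborated, and perborate is mild enough to leave it intact.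

Step 19
Reactants: 27 6α-hydroxy-5α-H Δ8-9-triflate
Product: 28 Δ8-6α-ol (4β,10α-bis-triethylsilyl ether)
Conditions: Pd(OAc)2 (5 mol %), PPh3 (10 mol %), Bu3N, HCO2H, DMF, 60 °C
Reagents that add atoms: none
Why: Palladium-catalysed formate reduction of a vinyl triflate (oxidative addition, formate exchange, loss of CO2, reductive elimination) replaces the triflate by hydrogen without moving the alkene.

Step 20
Reactants: 28 Δ8-6α-ol; 29 angelic acid
Product: 31 6α-angelate bis-triethylsilyl ether, via angelic 2,4,6-trichlorobenzoic anhydride 30 (not isolated)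
Conditions: 29, 2,4,6-trichlorobenzoyl chloride, Et3N, toluene, rt; then 28, 80 °C
Reagents that add atoms: none
Why: Yamaguchi-type esterification through the mixed anhydride, run without a nucleophilic catalyst so that the (Z)-alkene is not isomerised to the tiglate. Only the C6 hydroxyl is free.

Step 21
Reactants: 31 6α-angelate bis-triethylsilyl ether
Product: 32 6α-angeloyloxy-Δ8-4β,10α-diol
Conditions: HF·pyridine, pyridine, THF, 0 °C to rt
Reagents that add atoms: none
Why: Buffered fluoride cleaves both TES ethers; the ester is stable to these conditions, and no epoxide is yet present.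

Step 22
Reactants: 32 6α-angeloyloxy-Δ8-4β,10α-diol
Product: 33 target
Conditions: VO(acac)2 (5 mol %), t-BuOOH, CH2Cl2, 0 °C
Reagents that add atoms: tert-butyl hydroperoxide, CC(C)(C)OO
Why: Hydroxyl-directed epoxidation: the vanadium alkylperoxide bound to the 10α-hydroxyl delivers oxygen to the same face of the adjacent C8=C9 alkene, which is the syn outcome expected for a cycloheptenol. This sets C8 and C9; the conjugated ester alkene and the remote tertiary alcohol do not take part.

## Compound list

1 | prop-2-yn-1-ol | C#CCO | starting material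
2 | isopropylmagnesium chloride | CC(C)[Mg]Cl | starting material
3 | chelated alkenylmagnesium alkoxide (Mg cis to the CH2O group) | Cl[Mg]/C=C(\CO[Mg]Cl)C(C)C | intermediate
4 | 3-methyl-2-methylidenebutan-1-ol | C=C(CO)C(C)C | intermediate
5 | [(2R)-2-(propan-2-yl)oxiran-2-yl]methanol | OC[C@]1(C(C)C)CO1 | intermediate
6 | 2-methylallylmagnesium chloride | C=C(C)C[Mg]Cl | starting material
7 | (2R)-5-methyl-2-(propan-2-yl)hex-5-ene-1,2-diol | OC[C@](O)(C(C)C)CCC(C)=C | intermediate
8 | (2R)-5-methyl-2-(propan-2-yl)-1,2-bis(triethylsilyloxy)hex-5-ene | CC[Si](CC)(CC)OC[C@](O[Si](CC)(CC)CC)(C(C)C)CCC(C)=C | intermediate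
9 | (2R)-5-methyl-2-(propan-2-yl)-2-(triethylsilyloxy)hex-5-enal | O=C[C@](O[Si](CC)(CC)CC)(C(C)C)CCC(C)=C | intermediate
10 | 3-methylfuran-2-carboxylic acid | Cc1ccoc1C(=O)O | starting material
11 | 5-bromo-3-methylfuran-2-carboxylic acid | Cc1cc(Br)oc1C(=O)O | intermediate
12 | 2-bromo-4-methylfuran | Cc1coc(Br)c1 | intermediate
13 | (4-methylfuran-2-yl)lithium | [Li]c1cc(C)co1 | intermediate
14 | (1RS,2R)-5-methyl-1-(4-methylfuran-2-yl)-2-(propan-2-yl)-2-(triethylsilyloxy)hex-5-en-1-ol | OC(c1cc(C)co1)[C@](O[Si](CC)(CC)CC)(C(C)C)CCC(C)=C | intermediate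
15 | 6-hydroxy-5-methyl-2-[(3R)-2,6-dimethyl-3-(triethylsilyloxy)hept-6-en-3-yl]-2H-pyran-3(6H)-one (mixture at C2 and C6) | OC1OC([C@](O[Si](CC)(CC)CC)(C(C)C)CCC(C)=C)C(=O)C=C1C | intermediate
16 | 5-methyl-2-[(3R)-2,6-dimethyl-3-(triethylsilyloxy)hept-6-en-3-yl]-3-oxo-3,6-dihydro-2H-pyran-6-yl acetate (mixture at C2 and C6) | CC(=O)OC1OC([C@](O[Si](CC)(CC)CC)(C(C)C)CCC(C)=C)C(=O)C=C1C | intermediate
17 | 5-methyl-2-[(3R)-2,6-dimethyl-3-(triethylsilyloxy)hept-6-en-3-yl]-3-oxidopyrylium | [O-]c1cc(C)c[o+]c1[C@](O[Si](CC)(CC)CC)(C(C)C)CCC(C)=C | intermediate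
18 | tricyclic enone: C6 ketone, C7=C8 (8-methyl), C5–O–C9 bridge α, 1β-methyl, 4β-OTES, 4α-isopropyl | O=C1C=C(C)[C@@H]2C[C@@]3(C)CC[C@@](O[Si](CC)(CC)CC)(C(C)C)[C@]13O2 | intermediate
19 | saturated bridged ketone (8β-methyl) | O=C1C[C@H](C)[C@@H]2C[C@@]3(C)CC[C@@](O[Si](CC)(CC)CC)(C(C)C)[C@]13O2 | intermediate
20 | C6 hydrazone of 19 | NN=C1C[C@H](C)[C@@H]2C[C@@]3(C)CC[C@@](O[Si](CC)(CC)CC)(C(C)C)[C@]13O2 | intermediate
21 | bicyclic alkenol: C5=C6, 9α-OH, 8β-methyl, 1β-methyl, 4β-OTES | C[C@H]1CC=C2[C@@](C)(C[C@@H]1O)CC[C@@]2(O[Si](CC)(CC)CC)C(C)C | intermediate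
22 | Δ5-9-ketone | C[C@H]1CC=C2[C@@](C)(CC1=O)CC[C@@]2(O[Si](CC)(CC)CC)C(C)C | intermediate
23 | 9-(triethylsilyloxy)-Δ5,Δ9-diene | C[C@H]1CC=C2[C@@](C)(C=C1O[Si](CC)(CC)CC)CC[C@@]2(O[Si](CC)(CC)CC)C(C)C | intermediate
24 | 10α-(triethylsilyloxy)-Δ5-9-ketone | C[C@H]1CC=C2[C@@](C)([C@H](O[Si](CC)(CC)CC)C1=O)CC[C@@]2(O[Si](CC)(CC)CC)C(C)C | intermediate
25 | Δ5,Δ8-dienyl 9-triflate, 10α-OTES, 4β-OTES | CC1=C(OS(=O)(=O)C(F)(F)F)[C@@H](O[Si](CC)(CC)CC)[C@@]2(C)CC[C@@](O[Si](CC)(CC)CC)(C(C)C)C2=CC1 | intermediate
26 | C6 alkylborane (6α-boryl, 5α-H) | B[C@H]1CC(C)=C(OS(=O)(=O)C(F)(F)F)[C@@H](O[Si](CC)(CC)CC)[C@@]2(C)CC[C@@](O[Si](CC)(CC)CC)(C(C)C)[C@H]12 | intermediate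
27 | 6α-hydroxy-5α-H Δ8-9-triflate | O[C@H]1CC(C)=C(OS(=O)(=O)C(F)(F)F)[C@@H](O[Si](CC)(CC)CC)[C@@]2(C)CC[C@@](O[Si](CC)(CC)CC)(C(C)C)[C@H]12 | intermediate
28 | Δ8-6α-ol, 4β,10α-bis-TES ether | O[C@H]1CC(C)=C[C@@H](O[Si](CC)(CC)CC)[C@@]2(C)CC[C@@](O[Si](CC)(CC)CC)(C(C)C)[C@H]12 | intermediate
29 | angelic acid, (Z)-2-methylbut-2-enoic acid | C/C=C(/C)C(=O)O | starting material
30 | angelic 2,4,6-trichlorobenzoic anhydride | C/C=C(/C)C(=O)OC(=O)c1c(Cl)cc(Cl)cc1Cl | intermediate
31 | 6α-angelate, 4β,10α-bis-TES ether, Δ8 | C/C=C(/C)C(=O)O[C@H]1CC(C)=C[C@@H](O[Si](CC)(CC)CC)[C@@]2(C)CC[C@@](O[Si](CC)(CC)CC)(C(C)C)[C@H]12 | intermediate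
32 | 6α-angeloyloxy-Δ8-4β,10α-diol | C/C=C(/C)C(=O)O[C@H]1CC(C)=C[C@@H](O)[C@@]2(C)CC[C@@](O)(C(C)C)[C@H]12 | intermediate
33 | target | C/C=C(/C)C(=O)O[C@H]1C[C@@]2(C)O[C@H]2[C@@H](O)[C@@]2(C)CC[C@@](O)(C(C)C)[C@H]12 | target

## Step count and least certain steps

Total: 22 steps. Longest linear sequence: 20 steps (steps 1–5 and 8–22); steps 6 and 7 are a two-step side branch to the furan.

**Step 11 (key step).** Two things may go wrong. The facial discrimination may be poor, because the steric difference between silyloxy and isopropyl next to the oxido oxygen is modest and dipole repulsion between the two oxygens works against it. The unactivated, 1,1-disubstituted alkene may also add slowly, so that 17 dimerises. The fallback changes the control element from steric bias to hydrogen bonding and sets out from 14: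
- TBAF removes the silyl group to give (1RS,2R)-5-methyl-1-(4-methylfuran-2-yl)-2-(propan-2-yl)hex-5-ene-1,2-diol F1.
- Achmatowicz oxidation (NBS, aqueous THF) gives the hydroxypyranone hemiacetal F2.
- Acetylation takes the anomeric hydroxyl only and gives the acetate F3.
- Et3N then generates the hydroxy-substituted 3-oxidopyrylium F4. Its tertiary hydroxyl can hydrogen-bond to the oxido oxygen, which holds the C4 oxygen on the C6 side and the isopropyl group on the ring-oxygen side, the same topicity as required.
- The resulting 4β-hydroxy cycloadduct F5 is silylated (TESOTf, 2,6-lutidine) and the route is rejoined at 18.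

**Step 13.** Hydrazone formation at the hindered C6 carbonyl may be slow, protonation at C6 may outrun loss of the C5 alkoxide (plain Wolff–Kishner reduction with the bridge intact), or the tertiary silyl ether may be lost to the strong base. The fallback separates bridge cleavage from alkene formation and sets out from 19:
- SmI2 in THF/MeOH at −78 °C cleaves the α-alkoxy ketone to the 9α-hydroxy-6-ketone F6, with the C5 proton delivered on the α-face where the samarium alkoxide leaves.
- Acetylation gives the 9α-acetoxy-6-ketone F7.
- NaBH4 attacks anti to the angular methyl and gives the 9α-acetoxy-6β-ol F8.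
- POCl3 in pyridine eliminates the axial 6β-oxygen anti to H-5 and gives the 9α-acetoxy-Δ5-alkene F9.
- K2CO3 in MeOH returns to the route at 21.

**Step 15 (and, for the same reason, step 17).** Regiocontrol in the two kinetic deprotonations may be lost: C10 is a neopentyl methylene and competes with the C8 methine in step 15, and H-10 competes with H-8 in step 17. The fallback removes both choices and sets out from 22:
- TMSOTf/Et3N gives the more substituted Δ8-9-trimethylsilyl enol ether F10.
- Saegusa oxidation (catalytic Pd(OAc)2, O2, DMSO) gives the Δ5,Δ7-dien-9-one F11, whose carbonyl can enolise only toward C10.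
- LDA/TESCl gives the 9-triethylsilyloxy-Δ5,Δ7,Δ9-triene F12.
- mCPBA gives the 10α-triethylsilyloxy-Δ5,Δ7-dien-9-one F13.
- L-Selectride adds hydride to C7 (the 1,6-terminus C5 lies between two quaternary carbons), and the resulting C8=C9 enolate is trapped with PhNTf2, which rejoins the route at 25.

**Step 18.** Borane may attack from the β-face or from both faces, because the α-face carries the C4 isopropyl group and the C10 silyl ether. The fallback hydroborates before C10 is oxygenated, so that the α-face is freer, and then repeats the C9/C10 chemistry with C6 masked. It sets out from 21: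
- Benzoylation (BzCl, pyridine) gives the 9α-benzoate F14.
- Hydroboration and perborate oxidation give the 6α-hydroxy-5α-H 9α-benzoate F15.
- 4-Methoxybenzyl trichloroacetimidate with catalytic La(OTf)3 gives the 6α-PMB ether F16.
- K2CO3/MeOH frees the 9α-ol F17.
- Dess–Martin oxidation gives the 9-ketone F18.
- LDA/TESCl gives its Δ9 TES enol ether F19.
- mCPBA gives the 10α-triethylsilyloxy 9-ketone F20.
- KHMDS/PhNTf2 gives the Δ8-9-triflate F21.
- Pd(OAc)2/PPh3/Bu3N/HCO2H gives the Δ8 6α-PMB ether F22.
- DDQ in wet CH2Cl2 removes the PMB group and rejoins the route at 28.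

## Further compounds

F1 | step 11 | (1RS,2R)-5-methyl-1-(4-methylfuran-2-yl)-2-(propan-2-yl)hex-5-ene-1,2-diol | OC(c1cc(C)co1)[C@](O)(C(C)C)CCC(C)=C
F2 | step 11 | 6-hydroxy-2-[(3R)-3-hydroxy-2,6-dimethylhept-6-en-3-yl]-5-methyl-2H-pyran-3(6H)-one | OC1OC([C@](O)(C(C)C)CCC(C)=C)C(=O)C=C1C
F3 | step 11 | 2-[(3R)-3-hydroxy-2,6-dimethylhept-6-en-3-yl]-5-methyl-3-oxo-3,6-dihydro-2H-pyran-6-yl acetate | CC(=O)OC1OC([C@](O)(C(C)C)CCC(C)=C)C(=O)C=C1C
F4 | step 11 | 2-[(3R)-3-hydroxy-2,6-dimethylhept-6-en-3-yl]-5-methyl-3-oxidopyrylium | [O-]c1cc(C)c[o+]c1[C@](O)(C(C)C)CCC(C)=C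
F5 | step 11 | 4β-hydroxy cycloadduct (desilyl-18) | O=C1C=C(C)[C@@H]2C[C@@]3(C)CC[C@@](O)(C(C)C)[C@]13O2
F6 | step 13 | 9α-hydroxy-6-ketone (5α-H, 8β-methyl, 4β-OTES) | O=C1C[C@H](C)[C@@H](O)C[C@@]2(C)CC[C@@](O[Si](CC)(CC)CC)(C(C)C)[C@H]12
F7 | step 13 | 9α-acetoxy-6-ketone | O=C1C[C@H](C)[C@@H](OC(C)=O)C[C@@]2(C)CC[C@@](O[Si](CC)(CC)CC)(C(C)C)[C@H]12
F8 | step 13 | 9α-acetoxy-6β-ol | O[C@@H]1C[C@H](C)[C@@H](OC(C)=O)C[C@@]2(C)CC[C@@](O[Si](CC)(CC)CC)(C(C)C)[C@H]12
F9 | step 13 | 9α-acetoxy-Δ5-alkene (acetate of 21) | C[C@H]1CC=C2[C@@](C)(C[C@@H]1OC(C)=O)CC[C@@]2(O[Si](CC)(CC)CC)C(C)C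
F10 | step 15 | Δ5,Δ8-diene 9-trimethylsilyl enol ether | CC1=C(O[Si](C)(C)C)C[C@@]2(C)CC[C@@](O[Si](CC)(CC)CC)(C(C)C)C2=CC1
F11 | step 15 | Δ5,Δ7-dien-9-one | CC1=CC=C2[C@@](C)(CC1=O)CC[C@@]2(O[Si](CC)(CC)CC)C(C)C
F12 | step 15 | 9-triethylsilyloxy-Δ5,Δ7,Δ9-triene | CC1=CC=C2[C@@](C)(C=C1O[Si](CC)(CC)CC)CC[C@@]2(O[Si](CC)(CC)CC)C(C)C
F13 | step 15 | 10α-triethylsilyloxy-Δ5,Δ7-dien-9-one | CC1=CC=C2[C@@](C)([C@H](O[Si](CC)(CC)CC)C1=O)CC[C@@]2(O[Si](CC)(CC)CC)C(C)C
F14 | step 18 | 9α-benzoate of 21 | C[C@H]1CC=C2[C@@](C)(C[C@@H]1OC(=O)c1ccccc1)CC[C@@]2(O[Si](CC)(CC)CC)C(C)C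
F15 | step 18 | 6α-hydroxy-5α-H 9α-benzoate | O[C@H]1C[C@H](C)[C@@H](OC(=O)c3ccccc3)C[C@@]2(C)CC[C@@](O[Si](CC)(CC)CC)(C(C)C)[C@H]12
F16 | step 18 | 6α-(4-methoxybenzyloxy) 9α-benzoate | COc1ccc(cc1)CO[C@H]1C[C@H](C)[C@@H](OC(=O)c3ccccc3)C[C@@]2(C)CC[C@@](O[Si](CC)(CC)CC)(C(C)C)[C@H]12
F17 | step 18 | 6α-(4-methoxybenzyloxy)-9α-ol | COc1ccc(cc1)CO[C@H]1C[C@H](C)[C@@H](O)C[C@@]2(C)CC[C@@](O[Si](CC)(CC)CC)(C(C)C)[C@H]12
F18 | step 18 | 6α-(4-methoxybenzyloxy)-9-ketone | COc1ccc(cc1)CO[C@H]1C[C@H](C)C(=O)C[C@@]2(C)CC[C@@](O[Si](CC)(CC)CC)(C(C)C)[C@H]12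
F19 | step 18 | 6α-(4-methoxybenzyloxy)-Δ9 9-triethylsilyl enol ether | COc1ccc(cc1)CO[C@H]1C[C@H](C)C(O[Si](CC)(CC)CC)=C[C@@]2(C)CC[C@@](O[Si](CC)(CC)CC)(C(C)C)[C@H]12
F20 | step 18 | 6α-(4-methoxybenzyloxy)-10α-triethylsilyloxy-9-ketone | COc1ccc(cc1)CO[C@H]1C[C@H](C)C(=O)[C@@H](O[Si](CC)(CC)CC)[C@@]2(C)CC[C@@](O[Si](CC)(CC)CC)(C(C)C)[C@H]12
F21 | step 18 | 6α-(4-methoxybenzyloxy)-Δ8-9-triflate | COc1ccc(cc1)CO[C@H]1CC(C)=C(OS(=O)(=O)C(F)(F)F)[C@@H](O[Si](CC)(CC)CC)[C@@]2(C)CC[C@@](O[Si](CC)(CC)CC)(C(C)C)[C@H]12
F22 | step 18 | 6α-(4-methoxybenzyloxy)-Δ8-alkene (PMB ether of 28) | COc1ccc(cc1)CO[C@H]1CC(C)=C[C@@H](O[Si](CC)(CC)CC)[C@@]2(C)CC[C@@](O[Si](CC)(CC)CC)(C(C)C)[C@H]12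
A1 | alternative 1 | (7E,9E)-3-diazo-7-methylundeca-1,7,9-trien-4-one | C=CC(=[N+]=[N-])C(=O)CC/C(C)=C/C=C/C
A2 | alternative 1 | hydroazulene dienone (C4 ketone, C5=C6, C9=C10) | C1C[C@@H](C)C=C[C@@]2(C)CCC(=O)C2=1
A3 | alternative 2 | 3-methylcyclopent-2-en-1-one | CC1=CC(=O)CC1
A4 | alternative 2 | vinylmagnesium bromide | C=C[Mg]Br
A5 | alternative 2 | (3Z)-4-iodo-3-methylbut-3-enal | O=CC/C(C)=C\I
A6 | alternative 2 | trans-2,3-disubstituted cyclopentanone anti-aldol | O[C@@H](C/C(C)=C\I)[C@H]1C(=O)CC[C@]1(C)C=C
A7 | alternative 3 | seco iodo ketone (C7 iodide, C8 methyl ketone) | CC(=O)[C@H](OCOC)[C@@H](O[Si](C)(C)C(C)(C)C)[C@@]1(C)CC[C@@](O)(C(C)C)[C@@H]1[C@H](CI)O[Si](C)(C)C(C)(C)C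
A8 | alternative 3 | hydroazulane with C8 tertiary carbinol | CC(C)(C)[Si](C)(C)O[C@H]1C[C@@](C)(O)[C@H](OCOC)[C@@H](O[Si](C)(C)C(C)(C)C)[C@@]2(C)CC[C@@](O)(C(C)C)[C@H]12
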